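**Retrosynthetic overview**

1. The C40 chain is cut at C11'=C12' (last, Horner–Wadsworth–Emmons) and at C11=C12 (Wittig) into an ε-C15 phosphonate, the C10 trienedial and an acetylenic β-C15 phosphonium salt; both silyl ethers are removed at the end.
2. The β-ring is not formed in the route: it is bought as (4R,6R)-4-hydroxy-2,2,6-trimethylcyclohexanone and carried on through its enol triflate and a Sonogashira coupling with (E)-3-methylpent-2-en-4-yn-1-ol.
3. The ε-ring is the only ring that is formed: the C1'–C6' bond is closed by a proton-initiated cation–olefin cyclization of an acyclic (5R)-silyloxy dienoate made from (R)-epichlorohydrin, so C3' is bought and C6' is relayed from it.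
4. Enabling feature: in the ε-ring (cyclohexene C1'–C6') the gem-dimethyl quaternary carbon C1' is bonded to the allylic methine C6', the trisubstituted C4'=C5' alkene lies β,γ to C6', and the C3' oxygen is 1,3 to C1' and 1,4 to C6'. This is the footprint of Markovnikov protonation, 6-endo closure and proton loss through a chair that carries the C3' chirality across the ring.
5. Ring order: β-ring present from the start (separate branch); ε-ring closed in step 5; no other ring is made.

Key step: step 5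

Remark: the target is read as all-E (3R,3'R,6'R)-7,8-didehydro-β,ε-carotene-3,3'-diol; carotenoid numbering (primed locants for the ε half) is used for orientation.

**Route**

Step 1
Reactants: 1 (R)-epichlorohydrin
Product: 2 (2R)-1-chloro-4-methylpent-4-en-2-ol
Conditions: CH2=C(CH3)MgBr (1.1 equiv), CuI (10 mol %), THF, −40 °C; aq. NH4Cl
Reagents that add atoms: isopropenylmagnesium bromide, CC(=C)[Mg]Br
Why: copper-catalysed Grignard opening of the epoxide at its unsubstituted carbon (SN2) does not touch the stereocentre, so the configuration of 1 is carried over.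

Step 2
Reactants: 2 (2R)-1-chloro-4-methylpent-4-en-2-ol
Product: 4 (4R)-6-methylhept-6-en-1-yn-4-ol, via methallyl oxirane 3 (not isolated)
Conditions: LiC≡CH·H2NCH2CH2NH2 (3 equiv), DMSO, 5 °C → rt; aq. NH4Cl
Reagents that add atoms: lithium acetylide ethylenediamine complex, [Li+].[C-]#C.NCCN
Why: the acetylide first closes the chlorohydrin to the epoxide (intramolecular Williamson reaction) and then opens it at the CH2 terminus (SN2 alkynylation), so the carbinol centre is again untouched.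

Step 3
Reactants: 4 (4R)-6-methylhept-6-en-1-yn-4-ol
Product: 5 triisopropyl{[(4R)-6-methylhept-6-en-1-yn-4-yl]oxy}silane
Conditions: iPr3SiOTf, 2,6-lutidine, CH2Cl2, −78 → 0 °C
Reagents that add atoms: triisopropylsilyl trifluoromethanesulfonate, CC(C)[Si](C(C)C)(C(C)C)OS(=O)(=O)C(F)(F)F
Why: silyl triflate silylation of a secondary alcohol; the bulky, aryl-free TIPS ether is chosen to tolerate organoaluminium reagents, strong acid at low temperature and base.

Step 4
Reactants: 5 triisopropyl{[(4R)-6-methylhept-6-en-1-yn-4-yl]oxy}silane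
Product: 7 methyl (2E,5R)-3,7-dimethyl-5-(triisopropylsilyloxy)octa-2,7-dienoate, via alkenylalane 6 (not isolated)
Conditions: AlMe3 (2.5 equiv), Cp2ZrCl2 (0.25 equiv), CH2Cl2, 0 °C → rt; then ClCO2Me, rt
Reagents that add atoms: trimethylaluminium, C[Al](C)C; methyl chloroformate, COC(=O)Cl
Why: Negishi carboalumination adds methyl and aluminium syn across the terminal alkyne (methyl to the internal carbon) and leaves the 1,1-disubstituted alkene alone, and acylation of the alkenylalane with retention gives the (E)-enoate.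

Step 5
Reactants: 7 methyl (2E,5R)-3,7-dimethyl-5-(triisopropylsilyloxy)octa-2,7-dienoate
Product: 8 methyl (1R,4R)-2,6,6-trimethyl-4-(triisopropylsilyloxy)cyclohex-2-ene-1-carboxylate
Conditions: ClSO3H (3 equiv), 2-nitropropane, −78 °C (7 added slowly), 30 min; Et3N, −78 °C; aq. NaHCO3
Reagents that add atoms: none
Why: Markovnikov protonation of the isopropenyl group gives the tertiary cation at the future gem-dimethyl carbon, the α-carbon of the (E)-enoate captures it through a chair, and the tertiary ring cation then loses a proton from the ring CH2 next to the silyloxy carbon to give the trisubstituted ring alkene. The closest known reaction type is the low-temperature strong-acid cation–olefin cyclization of geranic and farnesoic esters to α-cyclogeranate rings (Stork–Eschenmoser mode). The single ring is closed in the 6-endo-trig mode with respect to the enoate alkene. The new stereocentre C1 is controlled by the (5R)-silyloxy centre: in the chair the OTIPS group (otherwise 1,3-diaxial to a methyl of the cationic carbon) and the ester (trans to the chain on the E alkene) both sit equatorial, which should give the 1,4-trans (1R,4R) ring. The step needs initiation at the isopropenyl group and not at the enoate alkene (secured by conjugation of the latter with the ester), kinetic proton loss to the 2-ene and not to the conjugated or exocyclic isomers (secured by low temperature and the hindered, ester-flanked C1–H), and survival of the silyl ether (TIPS, short contact at −78 °C).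

Step 6
Reactants: 8 methyl (1R,4R)-2,6,6-trimethyl-4-(triisopropylsilyloxy)cyclohex-2-ene-1-carboxylate; 9 ethyl (2E)-4-(diethoxyphosphoryl)-3-methylbut-2-enoate
Product: 12 ethyl (2E,4E)-3-methyl-5-[(1R,4R)-2,6,6-trimethyl-4-(triisopropylsilyloxy)cyclohex-2-en-1-yl]penta-2,4-dienoate, via lithio phosphonate 10 (not isolated), via ring aldehyde 11 (not isolated)
Conditions: iBu2AlH (1.1 equiv), CH2Cl2, −78 °C; then 10 (from 9, n-BuLi, THF–DMPU, −78 °C), −78 °C → rt; chromatography
Reagents that add atoms: none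
Why: one-pot half-reduction and Horner–Wadsworth–Emmons olefination, in which the aluminium hemiacetal releases the epimerisable aldehyde only as the vinylogous phosphonate anion consumes it; the new disubstituted alkene should form E, the trisubstituted alkene comes from the reagent, and the minor (2Z) isomer is removed by chromatography.

Step 7
Reactants: 12 ethyl (2E,4E)-3-methyl-5-[(1R,4R)-2,6,6-trimethyl-4-(triisopropylsilyloxy)cyclohex-2-en-1-yl]penta-2,4-dienoate
Product: 13 (2E,4E)-3-methyl-5-[(1R,4R)-2,6,6-trimethyl-4-(triisopropylsilyloxy)cyclohex-2-en-1-yl]penta-2,4-dien-1-ol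
Conditions: iBu2AlH (2.5 equiv), CH2Cl2, −78 °C; Rochelle salt work-up
Reagents that add atoms: none
Why: 1,2-reduction of a dienoate to the allylic alcohol by an aluminium hydride leaves the alkenes and the silyl ether untouched.

Step 8
Reactants: 13 (2E,4E)-3-methyl-5-[(1R,4R)-2,6,6-trimethyl-4-(triisopropylsilyloxy)cyclohex-2-en-1-yl]penta-2,4-dien-1-ol
Product: 15 diethyl {(2E,4E)-3-methyl-5-[(1R,4R)-2,6,6-trimethyl-4-(triisopropylsilyloxy)cyclohex-2-en-1-yl]penta-2,4-dien-1-yl}phosphonate, via allylic bromide 14 (not isolated)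
Conditions: CBr4, PPh3, CH2Cl2, −20 °C; then P(OEt)3, toluene, 90 °C
Reagents that add atoms: triethyl phosphite, CCOP(OCC)OCC
Why: Appel bromination of the primary allylic alcohol (SN2, alkene geometry kept) followed by Michaelis–Arbuzov reaction of the allylic bromide.

Step 9
Reactants: 16 (4R,6R)-4-hydroxy-2,2,6-trimethylcyclohexan-1-one
Product: 17 (4R,6R)-4-(tert-butyldimethylsilyloxy)-2,2,6-trimethylcyclohexan-1-one
Conditions: tBuMe2SiCl, imidazole, DMF, rt
Reagents that add atoms: tert-butyldimethylsilyl chloride, CC(C)(C)[Si](C)(C)Cl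
Why: standard silylation of the secondary alcohol, needed so that only the enolate oxygen is triflated in the next step.

Step 10
Reactants: 17 (4R,6R)-4-(tert-butyldimethylsilyloxy)-2,2,6-trimethylcyclohexan-1-one
Product: 19 (4R)-4-(tert-butyldimethylsilyloxy)-2,6,6-trimethylcyclohex-1-en-1-yl trifluoromethanesulfonate, via potassium enolate 18 (not isolated)
Conditions: KN(SiMe3)2, THF, −78 → 0 °C; then PhNTf2, −78 °C → rt
Reagents that add atoms: N-phenyl-bis(trifluoromethanesulfonimide), O=S(=O)(N(c1ccccc1)S(=O)(=O)C(F)(F)F)C(F)(F)F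
Why: the ketone has an α-hydrogen only at C6, so a single enolate forms and is O-triflated; the C6 stereocentre is removed on purpose and the C4 centre is untouched.

Step 11
Reactants: 19 (4R)-4-(tert-butyldimethylsilyloxy)-2,6,6-trimethylcyclohex-1-en-1-yl trifluoromethanesulfonate; 20 (2E)-3-methylpent-2-en-4-yn-1-ol
Product: 21 (2E)-5-[(4R)-4-(tert-butyldimethylsilyloxy)-2,6,6-trimethylcyclohex-1-en-1-yl]-3-methylpent-2-en-4-yn-1-ol
Conditions: Pd(PPh3)4 (5 mol %), CuI (10 mol %), iPr2NH, DMF, rt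
Reagents that add atoms: none
Why: Sonogashira coupling of an enol triflate with a terminal alkyne forms the ring–alkyne bond and keeps the (E) geometry of the enynol.

Step 12
Reactants: 21 (2E)-5-[(4R)-4-(tert-butyldimethylsilyloxy)-2,6,6-trimethylcyclohex-1-en-1-yl]-3-methylpent-2-en-4-yn-1-ol
Product: 23 tributyl{(2E)-5-[(4R)-4-(tert-butyldimethylsilyloxy)-2,6,6-trimethylcyclohex-1-en-1-yl]-3-methylpent-2-en-4-yn-1-yl}phosphonium bromide, via enynyl bromide 22 (not isolated)
Conditions: CBr4, PPh3 (1.0 equiv), CH2Cl2, −20 °C; then PBu3, EtOAc, 0 °C → rt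
Reagents that add atoms: carbon tetrabromide, BrC(Br)(Br)Br; tributylphosphine, CCCCP(CCCC)CCCC
Why: Appel bromination of the primary allylic alcohol and quaternisation of tributylphosphine by SN2 at the CH2 carbon, both without touching the trisubstituted alkene.

Step 13
Reactants: 23 tributyl{(2E)-5-[(4R)-4-(tert-butyldimethylsilyloxy)-2,6,6-trimethylcyclohex-1-en-1-yl]-3-methylpent-2-en-4-yn-1-yl}phosphonium bromide; 24 (2E,4E,6E)-2,7-dimethylocta-2,4,6-trienedial
Product: 26 (2E,4E,6E,8E,10E)-2,7,11-trimethyl-13-[(4R)-4-(tert-butyldimethylsilyloxy)-2,6,6-trimethylcyclohex-1-en-1-yl]trideca-2,4,6,8,10-pentaen-12-ynal, via phosphorus ylide 25 (not isolated)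
Conditions: NaOMe (1.1 equiv), CH2Cl2–MeOH, 0 °C, 23 added slowly to 24 (2.5 equiv), dark
Reagents that add atoms: none
Why: Wittig reaction of a semi-stabilised trialkylphosphonium ylide, which should give mainly the E alkene at C11=C12, with the dialdehyde in excess so that only one formyl group reacts.

Step 14
Reactants: 15 diethyl {(2E,4E)-3-methyl-5-[(1R,4R)-2,6,6-trimethyl-4-(triisopropylsilyloxy)cyclohex-2-en-1-yl]penta-2,4-dien-1-yl}phosphonate; 26 (2E,4E,6E,8E,10E)-2,7,11-trimethyl-13-[(4R)-4-(tert-butyldimethylsilyloxy)-2,6,6-trimethylcyclohex-1-en-1-yl]trideca-2,4,6,8,10-pentaen-12-ynal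
Product: 28 (3R,3'R,6'R)-3-(tert-butyldimethylsilyloxy)-3'-(triisopropylsilyloxy)-7,8-didehydro-β,ε-carotene, via phosphonate anion 27 (not isolated)
Conditions: KOtBu, THF, −40 °C; then 26, −40 → 0 °C, dark, argon
Reagents that add atoms: none
Why: Horner–Wadsworth–Emmons olefination of an allylic phosphonate anion with a polyenal should give the E C11'=C12' bond without a thermal isomerisation that could disturb the 9E enyne.

Step 15
Reactants: 28 (3R,3'R,6'R)-3-(tert-butyldimethylsilyloxy)-3'-(triisopropylsilyloxy)-7,8-didehydro-β,ε-carotene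
Product: 29 (3R,3'R,6'R)-7,8-didehydro-β,ε-carotene-3,3'-diol (the target)
Conditions: Bu4NF (4 equiv), THF, rt, dark, argon; crystallisation
Reagents that add atoms: none
Why: fluoride cleaves both silyl ethers under conditions that leave the polyene, the enyne and the acid-sensitive allylic 3'-alcohol alone.

**Compound list**

1 | (R)-epichlorohydrin, (2R)-2-(chloromethyl)oxirane | ClC[C@H]1CO1 | starting material
2 | (2R)-1-chloro-4-methylpent-4-en-2-ol | C=C(C)C[C@@H](O)CCl | intermediate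
3 | (2R)-2-(2-methylprop-2-en-1-yl)oxirane | C=C(C)C[C@@H]1CO1 | intermediate (not isolated)
4 | (4R)-6-methylhept-6-en-1-yn-4-ol | C=C(C)C[C@@H](O)CC#C | intermediate
5 | triisopropyl{[(4R)-6-methylhept-6-en-1-yn-4-yl]oxy}silane | C=C(C)C[C@@H](O[Si](C(C)C)(C(C)C)C(C)C)CC#C | intermediate
6 | [(1E,4R)-2,6-dimethyl-4-(triisopropylsilyloxy)hepta-1,6-dien-1-yl]dimethylalane | C=C(C)C[C@@H](O[Si](C(C)C)(C(C)C)C(C)C)C/C(C)=C/[Al](C)C | intermediate (not isolated)
7 | methyl (2E,5R)-3,7-dimethyl-5-(triisopropylsilyloxy)octa-2,7-dienoate | C=C(C)C[C@@H](O[Si](C(C)C)(C(C)C)C(C)C)C/C(C)=C/C(=O)OC | intermediate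
8 | methyl (1R,4R)-2,6,6-trimethyl-4-(triisopropylsilyloxy)cyclohex-2-ene-1-carboxylate (1,4-trans) | CC1=C[C@H](O[Si](C(C)C)(C(C)C)C(C)C)CC(C)(C)[C@H]1C(=O)OC | intermediate
9 | ethyl (2E)-4-(diethoxyphosphoryl)-3-methylbut-2-enoate | CCOC(=O)/C=C(\C)CP(=O)(OCC)OCC | starting material
10 | lithium salt of the α-phosphoryl carbanion of 9 | CCOC(=O)/C=C(\C)[CH-]P(=O)(OCC)OCC.[Li+] | intermediate (not isolated)
11 | (1R,4R)-2,6,6-trimethyl-4-(triisopropylsilyloxy)cyclohex-2-ene-1-carbaldehyde | CC1=C[C@H](O[Si](C(C)C)(C(C)C)C(C)C)CC(C)(C)[C@H]1C=O | intermediate (not isolated)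
12 | ethyl (2E,4E)-3-methyl-5-[(1R,4R)-2,6,6-trimethyl-4-(triisopropylsilyloxy)cyclohex-2-en-1-yl]penta-2,4-dienoate | CC1=C[C@H](O[Si](C(C)C)(C(C)C)C(C)C)CC(C)(C)[C@H]1/C=C/C(C)=C/C(=O)OCC | intermediate
13 | (2E,4E)-3-methyl-5-[(1R,4R)-2,6,6-trimethyl-4-(triisopropylsilyloxy)cyclohex-2-en-1-yl]penta-2,4-dien-1-ol | CC1=C[C@H](O[Si](C(C)C)(C(C)C)C(C)C)CC(C)(C)[C@H]1/C=C/C(C)=C/CO | intermediate
14 | {[(1R,4R)-4-[(1E,3E)-5-bromo-3-methylpenta-1,3-dien-1-yl]-3,5,5-trimethylcyclohex-2-en-1-yl]oxy}triisopropylsilane | CC1=C[C@H](O[Si](C(C)C)(C(C)C)C(C)C)CC(C)(C)[C@H]1/C=C/C(C)=C/CBr | intermediate (not isolated)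
15 | diethyl {(2E,4E)-3-methyl-5-[(1R,4R)-2,6,6-trimethyl-4-(triisopropylsilyloxy)cyclohex-2-en-1-yl]penta-2,4-dien-1-yl}phosphonate | CC1=C[C@H](O[Si](C(C)C)(C(C)C)C(C)C)CC(C)(C)[C@H]1/C=C/C(C)=C/CP(=O)(OCC)OCC | intermediate
16 | (4R,6R)-4-hydroxy-2,2,6-trimethylcyclohexan-1-one | O=C1C(C)(C)C[C@H](O)C[C@H]1C | starting material
17 | (4R,6R)-4-(tert-butyldimethylsilyloxy)-2,2,6-trimethylcyclohexan-1-one | O=C1C(C)(C)C[C@H](O[Si](C)(C)C(C)(C)C)C[C@H]1C | intermediate
18 | potassium (4R)-4-(tert-butyldimethylsilyloxy)-2,6,6-trimethylcyclohex-1-en-1-olate | CC1=C([O-])C(C)(C)C[C@H](O[Si](C)(C)C(C)(C)C)C1.[K+] | intermediate (not isolated)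
19 | (4R)-4-(tert-butyldimethylsilyloxy)-2,6,6-trimethylcyclohex-1-en-1-yl trifluoromethanesulfonate | CC1=C(OS(=O)(=O)C(F)(F)F)C(C)(C)C[C@H](O[Si](C)(C)C(C)(C)C)C1 | intermediate
20 | (2E)-3-methylpent-2-en-4-yn-1-ol | C#C/C(C)=C/CO | starting material
21 | (2E)-5-[(4R)-4-(tert-butyldimethylsilyloxy)-2,6,6-trimethylcyclohex-1-en-1-yl]-3-methylpent-2-en-4-yn-1-ol | CC1=C(C#C/C(C)=C/CO)C(C)(C)C[C@H](O[Si](C)(C)C(C)(C)C)C1 | intermediate
22 | {[(1R)-4-[(3E)-5-bromo-3-methylpent-3-en-1-yn-1-yl]-3,5,5-trimethylcyclohex-3-en-1-yl]oxy}(tert-butyl)dimethylsilane | CC1=C(C#C/C(C)=C/CBr)C(C)(C)C[C@H](O[Si](C)(C)C(C)(C)C)C1 | intermediate (not isolated)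
23 | tributyl{(2E)-5-[(4R)-4-(tert-butyldimethylsilyloxy)-2,6,6-trimethylcyclohex-1-en-1-yl]-3-methylpent-2-en-4-yn-1-yl}phosphonium bromide | CC1=C(C#C/C(C)=C/C[P+](CCCC)(CCCC)CCCC)C(C)(C)C[C@H](O[Si](C)(C)C(C)(C)C)C1.[Br-] | intermediate
24 | (2E,4E,6E)-2,7-dimethylocta-2,4,6-trienedial | O=C/C(C)=C/C=C/C=C(\C)C=O | starting material
25 | tributyl{(2E)-5-[(4R)-4-(tert-butyldimethylsilyloxy)-2,6,6-trimethylcyclohex-1-en-1-yl]-3-methylpent-2-en-4-yn-1-ylidene}phosphorane | CC1=C(C#C/C(C)=C/C=P(CCCC)(CCCC)CCCC)C(C)(C)C[C@H](O[Si](C)(C)C(C)(C)C)C1 | intermediate (not isolated)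
26 | (2E,4E,6E,8E,10E)-2,7,11-trimethyl-13-[(4R)-4-(tert-butyldimethylsilyloxy)-2,6,6-trimethylcyclohex-1-en-1-yl]trideca-2,4,6,8,10-pentaen-12-ynal, the (3R)-3-silyloxy-7,8-didehydro-12'-apo-β-caroten-12'-al | CC1=C(C#C/C(C)=C/C=C/C(C)=C/C=C/C=C(\C)C=O)C(C)(C)C[C@H](O[Si](C)(C)C(C)(C)C)C1 | intermediate
27 | potassium salt of the α-phosphoryl carbanion of 15 | CC1=C[C@H](O[Si](C(C)C)(C(C)C)C(C)C)CC(C)(C)[C@H]1/C=C/C(C)=C/[CH-]P(=O)(OCC)OCC.[K+] | intermediate (not isolated)
28 | (3R,3'R,6'R)-3-(tert-butyldimethylsilyloxy)-3'-(triisopropylsilyloxy)-7,8-didehydro-β,ε-carotene | CC1=C[C@H](O[Si](C(C)C)(C(C)C)C(C)C)CC(C)(C)[C@H]1/C=C/C(C)=C/C=C/C(C)=C/C=C/C=C(C)/C=C/C=C(\C)C#CC1=C(C)C[C@@H](O[Si](C)(C)C(C)(C)C)CC1(C)C | intermediate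
29 | (3R,3'R,6'R)-7,8-didehydro-β,ε-carotene-3,3'-diol | CC1=C[C@H](O)CC(C)(C)[C@H]1/C=C/C(C)=C/C=C/C(C)=C/C=C/C=C(C)/C=C/C=C(\C)C#CC1=C(C)C[C@@H](O)CC1(C)C | target

**Step count**

Total: 15 steps. Longest linear sequence: 10 steps (steps 1–8, 14, 15).

**Steps most likely to fail**

Step 5. What may go wrong: protonation at the enoate instead of the isopropenyl group, loss of the silyl ether or fragmentation of the β-silyloxy cation in the strong acid, and proton loss to the conjugated or exocyclic alkene. The fallback sets out from 7 and comes back at 8. It replaces the Brønsted acid by an amine-buffered electrophilic mercuration: 7 is treated with the Hg(OTf)2·N,N-dimethylaniline complex in MeNO2 at −20 °C, which attacks only the isopropenyl group and triggers the same 6-endo closure without free strong acid. Exchange with aqueous NaCl gives methyl (1S,4R)-6-(chloromercuriomethyl)-2,6-dimethyl-4-(triisopropylsilyloxy)cyclohex-2-ene-1-carboxylate F1 (either configuration at C6, which is lost next). Reductive demercuration with NaBH4 in THF–aqueous NaOH turns the CH2HgCl group into the second methyl group and gives 8.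

Step 6. What may go wrong: over-reduction of the ester to the alcohol, and epimerisation at C1 or migration of the ring alkene into conjugation while the aldehyde meets the basic phosphonate. The fallback sets out from 8 and comes back at 12, and it reverses the polarity so that C1 is never α to a carbonyl group during the olefination. Reduction of 8 with LiAlH4 in Et2O gives [(1R,4R)-2,6,6-trimethyl-4-(triisopropylsilyloxy)cyclohex-2-en-1-yl]methanol F2. Mitsunobu thioetherification with 1-phenyl-1H-tetrazole-5-thiol (PPh3, diisopropyl azodicarboxylate) gives 1-phenyl-5-({[(1R,4R)-2,6,6-trimethyl-4-(triisopropylsilyloxy)cyclohex-2-en-1-yl]methyl}sulfanyl)-1H-tetrazole F3, and oxidation with (NH4)6Mo7O24·4H2O and H2O2 in EtOH gives 1-phenyl-5-({[(1R,4R)-2,6,6-trimethyl-4-(triisopropylsilyloxy)cyclohex-2-en-1-yl]methyl}sulfonyl)-1H-tetrazole F4. Julia–Kocienski olefination of F4 (KN(SiMe3)2, DME, −60 °C) with commercial ethyl (2E)-3-methyl-4-oxobut-2-enoate gives 12.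

Step 13. What may go wrong: rotation about the C9–C10 bond in the delocalised enynyl ylide, which would erode the 9E geometry, and olefination of both formyl groups of the dialdehyde. The fallback sets out from 15, 24 and 21 and comes back at 28; it changes the order of the couplings so that the enyne is only ever an electrophile. Olefination of an excess of 24 with the potassium salt of 15 (KOtBu, THF, −40 °C) gives (2E,4E,6E,8E,10E,12E)-2,7,11-trimethyl-13-[(1R,4R)-2,6,6-trimethyl-4-(triisopropylsilyloxy)cyclohex-2-en-1-yl]trideca-2,4,6,8,10,12-hexaenal F5. Reduction with NaBH4 in MeOH–THF gives the corresponding (2E,4E,6E,8E,10E,12E)-trideca-2,4,6,8,10,12-hexaen-1-ol F6, and Appel bromination followed by P(OEt)3 gives the corresponding diethyl (2E,4E,6E,8E,10E,12E)-trideca-2,4,6,8,10,12-hexaen-1-ylphosphonate F7. Separately, oxidation of 21 with MnO2 in CH2Cl2 gives (2E)-5-[(4R)-4-(tert-butyldimethylsilyloxy)-2,6,6-trimethylcyclohex-1-en-1-yl]-3-methylpent-2-en-4-ynal F8. Olefination of F8 with the potassium salt of F7 (KOtBu, THF, −40 → 0 °C) forms C11=C12 and gives 28.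

Further compounds
F1 | step 5 | methyl (1S,4R)-6-(chloromercuriomethyl)-2,6-dimethyl-4-(triisopropylsilyloxy)cyclohex-2-ene-1-carboxylate (C6 undefined) | CC1=C[C@H](O[Si](C(C)C)(C(C)C)C(C)C)CC(C)(C[Hg]Cl)[C@H]1C(=O)OC
F2 | step 6 | [(1R,4R)-2,6,6-trimethyl-4-(triisopropylsilyloxy)cyclohex-2-en-1-yl]methanol | CC1=C[C@H](O[Si](C(C)C)(C(C)C)C(C)C)CC(C)(C)[C@H]1CO
F3 | step 6 | 1-phenyl-5-({[(1R,4R)-2,6,6-trimethyl-4-(triisopropylsilyloxy)cyclohex-2-en-1-yl]methyl}sulfanyl)-1H-tetrazole | CC1=C[C@H](O[Si](C(C)C)(C(C)C)C(C)C)CC(C)(C)[C@H]1CSc1nnnn1-c1ccccc1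
F4 | step 6 | 1-phenyl-5-({[(1R,4R)-2,6,6-trimethyl-4-(triisopropylsilyloxy)cyclohex-2-en-1-yl]methyl}sulfonyl)-1H-tetrazole | CC1=C[C@H](O[Si](C(C)C)(C(C)C)C(C)C)CC(C)(C)[C@H]1CS(=O)(=O)c1nnnn1-c1ccccc1
F5 | step 13 | (2E,4E,6E,8E,10E,12E)-2,7,11-trimethyl-13-[(1R,4R)-2,6,6-trimethyl-4-(triisopropylsilyloxy)cyclohex-2-en-1-yl]trideca-2,4,6,8,10,12-hexaenal | CC1=C[C@H](O[Si](C(C)C)(C(C)C)C(C)C)CC(C)(C)[C@H]1/C=C/C(C)=C/C=C/C(C)=C/C=C/C=C(\C)C=O
F6 | step 13 | (2E,4E,6E,8E,10E,12E)-2,7,11-trimethyl-13-[(1R,4R)-2,6,6-trimethyl-4-(triisopropylsilyloxy)cyclohex-2-en-1-yl]trideca-2,4,6,8,10,12-hexaen-1-ol | CC1=C[C@H](O[Si](C(C)C)(C(C)C)C(C)C)CC(C)(C)[C@H]1/C=C/C(C)=C/C=C/C(C)=C/C=C/C=C(\C)CO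
F7 | step 13 | diethyl {(2E,4E,6E,8E,10E,12E)-2,7,11-trimethyl-13-[(1R,4R)-2,6,6-trimethyl-4-(triisopropylsilyloxy)cyclohex-2-en-1-yl]trideca-2,4,6,8,10,12-hexaen-1-yl}phosphonate | CC1=C[C@H](O[Si](C(C)C)(C(C)C)C(C)C)CC(C)(C)[C@H]1/C=C/C(C)=C/C=C/C(C)=C/C=C/C=C(\C)CP(=O)(OCC)OCC
F8 | step 13 | (2E)-5-[(4R)-4-(tert-butyldimethylsilyloxy)-2,6,6-trimethylcyclohex-1-en-1-yl]-3-methylpent-2-en-4-ynal | CC1=C(C#C/C(C)=C/C=O)C(C)(C)C[C@H](O[Si](C)(C)C(C)(C)C)C1
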